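**Plan**
1. Retrosynthesis: the C4 ketone and the C5/C7 phenols are unmasked last, from a silyl-capped C4 carbinol and two MOM ethers. The central cut is the aryl ether bond O1–C8a of ring C, formed by palladium-catalysed coupling of the C2 hydroxyl with a C8a triflate.
2. Enabling feature: the ring C oxygen O1 is bonded on one side to C2, the benzylic stereocentre, and on the other to the aromatic carbon C8a of ring A. The aryl side can therefore be closed last, with the C2–O bond already in place from a carbinol.
3. Further cuts: C2–H (ketone reduction), C3–C4 (aldol of 4-methoxyacetophenone with a ring A aldehyde), C4a–CHO, C8–prenyl (aryl ether Claisen rearrangement) and the C8a oxygen (C–H borylation/oxidation of bis-MOM 2-methylresorcinol).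
4. Forward: ring A is fully substituted first (steps 1–7), the C2–C3 unit with ring B is joined by the aldol (step 8), ring C closes in the palladium step, then desilylation, oxidation and MOM removal follow.
5. Stereochemistry: C2 (S), the only stereocentre of the target, comes from a Corey–Bakshi–Shibata reduction of the aryl ketone and is carried through with retention. C4 is left uncontrolled because it ends as the carbonyl carbon.

Key step: step 11

Remarks: Flavanone numbering is used for all intermediates (O1, C2, C3, C4, C4a, C5 to C8, C8a; ring A the fused benzene ring, ring B the 4-methoxyphenyl group, ring C the pyran ring). The C4 carbinol is made racemic on purpose, so from step 10 to step 12 each compound is the pair of C4 epimers with C2 uniformly S, and the pair converges in step 13. The C4 oxygen is capped as a silyl ether before the palladium step so that it cannot bind palladium next to the insertion site or attack the neighbouring triflate. 2-Methylresorcinol, 2-methylbut-3-yn-2-ol and 4-methoxyacetophenone are taken as purchased.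

**Step 1**
Reactants: 1 2-methylresorcinol (2-methylbenzene-1,3-diol)
Product: 2 1,3-bis(methoxymethoxy)-2-methylbenzene
Conditions: NaH, MOMCl, DMF, 0 °C → rt
Reagents that add atoms: chloromethyl methyl ether, COCCl
Why: Williamson O-alkylation of both sodium phenoxides with the reactive chloromethyl ether should give the bis-MOM ether, which masks O5 and O7 with a group that tolerates every basic, reductive and palladium step ahead.

**Step 2**
Reactants: 2 1,3-bis(methoxymethoxy)-2-methylbenzene
Product: 4 3,5-bis(methoxymethoxy)-4-methylphenol, via aryl pinacol boronate 3 (not isolated)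
Conditions: [Ir(OMe)(cod)]2 (cat.), 4,4'-di-tert-butyl-2,2'-bipyridine, HBpin, THF, 60 °C; then aq. NaOH, 30% H2O2, 0 °C
Reagents that add atoms: pinacolborane, [H]B1OC(C)(C)C(C)(C)O1 (the boryl group of 3); hydrogen peroxide, OO (the phenol oxygen of 4)
Why: Sterically governed iridium-catalysed C–H borylation should touch only the one ring hydrogen without an ortho substituent (para to the methyl group), and one-pot oxidation of the C–B bond then places the hydroxyl at that carbon, the future C8a.

**Step 3**
Reactants: 4 3,5-bis(methoxymethoxy)-4-methylphenol; 5 2-methylbut-3-yn-2-ol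
Product: 7 1,3-bis(methoxymethoxy)-2-methyl-5-[(2-methylbut-3-yn-2-yl)oxy]benzene, via 2-methylbut-3-yn-2-yl trifluoroacetate 6 (not isolated)
Conditions: 5, (CF3CO)2O, DBU, MeCN, –5 °C; then 4, CuCl2 (cat.), DBU, MeCN, 0 °C
Reagents that add atoms: trifluoroacetic anhydride, O=C(OC(=O)C(F)(F)F)C(F)(F)F (the acyl group of 6; no atom of it remains in 7)
Why: Copper-catalysed propargylic substitution of the in situ trifluoroacetate by the phenoxide is the standard way to a tertiary aryl 1,1-dimethylpropargyl ether, where a direct SN2 alkylation would fail.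

**Step 4**
Reactants: 7 1,3-bis(methoxymethoxy)-2-methyl-5-[(2-methylbut-3-yn-2-yl)oxy]benzene
Product: 8 1,3-bis(methoxymethoxy)-2-methyl-5-[(2-methylbut-3-en-2-yl)oxy]benzene
Conditions: H2 (1 atm), Pd/CaCO3 poisoned with Pb(OAc)2, quinoline, EtOAc, rt
Reagents that add atoms: none
Why: Lindlar semihydrogenation should stop at the terminal alkene and give the 1,1-dimethylallyl aryl ether needed for the sigmatropic shift.

**Step 5**
Reactants: 8 1,3-bis(methoxymethoxy)-2-methyl-5-[(2-methylbut-3-en-2-yl)oxy]benzene
Product: 10 3,5-bis(methoxymethoxy)-4-methyl-2-(3-methylbut-2-en-1-yl)phenol, via ortho-dienone 9 (not isolated)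
Conditions: o-xylene, 130 °C
Reagents that add atoms: none
Why: In the aromatic Claisen rearrangement the [3,3] shift carries the allyl unit to one of the two equivalent ortho carbons with allylic transposition, so the tertiary ether becomes a linear prenyl group at the future C8, and tautomerisation of the dienone restores the phenol.

**Step 6**
Reactants: 10 3,5-bis(methoxymethoxy)-4-methyl-2-(3-methylbut-2-en-1-yl)phenol
Product: 12 2-hydroxy-4,6-bis(methoxymethoxy)-5-methyl-3-(3-methylbut-2-en-1-yl)benzaldehyde, via hydroxymethyl phenol 11 (not isolated)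
Conditions: MgCl2, Et3N, (CH2O)n, MeCN, 80 °C
Reagents that add atoms: formaldehyde (from paraformaldehyde), C=O
Why: In the magnesium-mediated ortho-formylation (Casnati–Skattebøl) the magnesium phenoxide delivers formaldehyde to the only free ring position, which is ortho to the hydroxyl, and a second formaldehyde oxidises the benzylic alkoxide by hydride transfer, all under basic conditions that spare the MOM ethers and the prenyl group.

**Step 7**
Reactants: 12 2-hydroxy-4,6-bis(methoxymethoxy)-5-methyl-3-(3-methylbut-2-en-1-yl)benzaldehyde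
Product: 13 2-formyl-3,5-bis(methoxymethoxy)-4-methyl-6-(3-methylbut-2-en-1-yl)phenyl trifluoromethanesulfonate
Conditions: PhNTf2, Et3N, DMAP (cat.), CH2Cl2, 0 °C → rt
Reagents that add atoms: N-phenylbis(trifluoromethanesulfonimide), O=S(=O)(N(c1ccccc1)S(=O)(=O)C(F)(F)F)C(F)(F)F
Why: O-sulfonylation of the phenoxide with this mild triflyl donor turns the C8a oxygen into the leaving group for palladium and activates the aldehyde, without the strong acid that triflic anhydride would release onto the MOM ethers.

**Step 8**
Reactants: 13 2-formyl-3,5-bis(methoxymethoxy)-4-methyl-6-(3-methylbut-2-en-1-yl)phenyl trifluoromethanesulfonate; 14 4-methoxyacetophenone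
Product: 16 rac-2-[1-hydroxy-3-(4-methoxyphenyl)-3-oxopropyl]-3,5-bis(methoxymethoxy)-4-methyl-6-(3-methylbut-2-en-1-yl)phenyl trifluoromethanesulfonate, via lithium enolate 15 (not isolated)
Conditions: 14, LiN(iPr)2, THF, –78 °C; then 13, –78 °C; AcOH quench at –78 °C
Reagents that add atoms: lithium diisopropylamide, [Li]N(C(C)C)C(C)C (the lithium of 15; no atom of it remains in 16)
Why: Directed aldol addition of the preformed lithium enolate of the methyl ketone to the non-enolisable aldehyde forms the C3–C4 bond, and the new C4 carbinol is deliberately racemic because C4 becomes the carbonyl carbon later.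

**Step 9**
Reactants: 16 rac-2-[1-hydroxy-3-(4-methoxyphenyl)-3-oxopropyl]-3,5-bis(methoxymethoxy)-4-methyl-6-(3-methylbut-2-en-1-yl)phenyl trifluoromethanesulfonate
Product: 17 rac-2-[1-(tert-butyldimethylsilyloxy)-3-(4-methoxyphenyl)-3-oxopropyl]-3,5-bis(methoxymethoxy)-4-methyl-6-(3-methylbut-2-en-1-yl)phenyl trifluoromethanesulfonate
Conditions: TBSOTf, 2,6-lutidine, CH2Cl2, –78 °C
Reagents that add atoms: tert-butyldimethylsilyl trifluoromethanesulfonate, CC(C)(C)[Si](C)(C)OS(=O)(=O)C(F)(F)F
Why: Silylation of the hindered secondary alcohol with the silyl triflate and a hindered base is fast at low temperature, where the β-hydroxy ketone should not dehydrate and the aryl MOM ethers should not be attacked.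

**Step 10**
Reactants: 17 rac-2-[1-(tert-butyldimethylsilyloxy)-3-(4-methoxyphenyl)-3-oxopropyl]-3,5-bis(methoxymethoxy)-4-methyl-6-(3-methylbut-2-en-1-yl)phenyl trifluoromethanesulfonate
Product: 18 2-[(3S)-1-(tert-butyldimethylsilyloxy)-3-hydroxy-3-(4-methoxyphenyl)propyl]-3,5-bis(methoxymethoxy)-4-methyl-6-(3-methylbut-2-en-1-yl)phenyl trifluoromethanesulfonate (both epimers at C1 of the propyl chain, which is C4)
Conditions: (R)-2-methyl-CBS-oxazaborolidine [(R)-1-methyl-3,3-diphenyltetrahydro-1H,3H-pyrrolo[1,2-c][1,3,2]oxazaborole] (20 mol %), catecholborane, toluene, –78 → –30 °C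
Reagents that add atoms: none
Why: In the Corey–Bakshi–Shibata reduction the ketone binds the (R)-oxazaborolidine with the 4-methoxyphenyl group as the large substituent and takes hydride on its Re face, which sets C2 as S under catalyst control in both C4 epimers, while catecholborane at low temperature leaves the prenyl alkene alone.

**Step 11**
Reactants: 18 2-[(3S)-1-(tert-butyldimethylsilyloxy)-3-hydroxy-3-(4-methoxyphenyl)propyl]-3,5-bis(methoxymethoxy)-4-methyl-6-(3-methylbut-2-en-1-yl)phenyl trifluoromethanesulfonate
Product: 19 (2S)-4-(tert-butyldimethylsilyloxy)-5,7-bis(methoxymethoxy)-2-(4-methoxyphenyl)-6-methyl-8-(3-methylbut-2-en-1-yl)chromane (both C4 epimers)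
Conditions: Pd(OAc)2 (5 mol %), tBuXPhos [2-di-tert-butylphosphino-2',4',6'-triisopropylbiphenyl] (7.5 mol %), K3PO4, toluene, 80 °C
Reagents that add atoms: none
Why: Zerovalent palladium, generated in situ from Pd(OAc)2 and the phosphine, inserts into the C8a–OTf bond, the C2 hydroxyl binds and is deprotonated by K3PO4 to a seven-membered aryl alkoxide complex of divalent palladium (Pd, O1, C2, C3, C4, C4a, C8a), and C–O reductive elimination forms the O1–C8a bond. The closest known reaction is the Buchwald–Hartwig-type intramolecular etherification of aryl halides and sulfonates by secondary alcohols, an established route to chromans. Ring C closes as a six-membered ring by ipso substitution at C8a, the alcohol oxygen being tethered through C2, C3, C4 and C4a. No stereocentre is formed: C2 keeps its S configuration because its C–O bond is never broken, and both C4 epimers should cyclise. The step needs reductive elimination to outrun β-hydride elimination of the alkoxide, which the bulky di-tert-butyl biaryl phosphine favours, and it needs the C2 oxygen to be the only nucleophile, which the silyl ether on the C4 oxygen secures by keeping that oxygen away from palladium and from the sulfur of the neighbouring triflate. Oxidative addition at the doubly ortho-substituted carbon is helped by the two MOM-oxygens being meta to C8a, so they do not donate into the C–OTf carbon.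

**Step 12**
Reactants: 19 (2S)-4-(tert-butyldimethylsilyloxy)-5,7-bis(methoxymethoxy)-2-(4-methoxyphenyl)-6-methyl-8-(3-methylbut-2-en-1-yl)chromane
Product: 20 (2S)-5,7-bis(methoxymethoxy)-2-(4-methoxyphenyl)-6-methyl-8-(3-methylbut-2-en-1-yl)chroman-4-ol (both C4 epimers)
Conditions: TBAF, THF, 0 °C → rt
Reagents that add atoms: none
Why: Fluoride-driven Si–O cleavage frees the C4 hydroxyl under basic conditions, which spare the MOM acetals and avoid the acid that would ionise this electron-rich benzylic position.

**Step 13**
Reactants: 20 (2S)-5,7-bis(methoxymethoxy)-2-(4-methoxyphenyl)-6-methyl-8-(3-methylbut-2-en-1-yl)chroman-4-ol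
Product: 21 (2S)-5,7-bis(methoxymethoxy)-2-(4-methoxyphenyl)-6-methyl-8-(3-methylbut-2-en-1-yl)chroman-4-one
Conditions: Dess–Martin periodinane, pyridine, CH2Cl2, 0 °C → rt
Reagents that add atoms: none
Why: Buffered Dess–Martin oxidation of the secondary benzylic alcohol is close to neutral, so both C4 epimers should converge on one ketone while the prenyl alkene, the acetals and the C2 centre are left untouched.

**Step 14**
Reactants: 21 (2S)-5,7-bis(methoxymethoxy)-2-(4-methoxyphenyl)-6-methyl-8-(3-methylbut-2-en-1-yl)chroman-4-one
Product: 22 (2S)-5,7-dihydroxy-2-(4-methoxyphenyl)-6-methyl-8-(3-methylbut-2-en-1-yl)chroman-4-one (CNP0252391.1)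
Conditions: 3 M aq. HCl, MeOH, 40 °C
Reagents that add atoms: none
Why: Acid-catalysed acetal exchange with methanol removes both MOM groups as dimethoxymethane, and the mild temperature and short time are chosen so that O7 does not add to the prenyl alkene and the C2–O1 bond is not ionised.

**Compound list**
1 | 2-methylresorcinol (2-methylbenzene-1,3-diol) | Cc1c(O)cccc1O | starting material
2 | 1,3-bis(methoxymethoxy)-2-methylbenzene | Cc1c(OCOC)cccc1OCOC | intermediate
3 | 2-[3,5-bis(methoxymethoxy)-4-methylphenyl]-4,4,5,5-tetramethyl-1,3,2-dioxaborolane | Cc1c(OCOC)cc(B2OC(C)(C)C(C)(C)O2)cc1OCOC | intermediate (not isolated)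
4 | 3,5-bis(methoxymethoxy)-4-methylphenol | Cc1c(OCOC)cc(O)cc1OCOC | intermediate
5 | 2-methylbut-3-yn-2-ol | CC(C)(O)C#C | starting material
6 | 2-methylbut-3-yn-2-yl trifluoroacetate | CC(C)(OC(=O)C(F)(F)F)C#C | intermediate (not isolated)
7 | 1,3-bis(methoxymethoxy)-2-methyl-5-[(2-methylbut-3-yn-2-yl)oxy]benzene | Cc1c(OCOC)cc(OC(C)(C)C#C)cc1OCOC | intermediate
8 | 1,3-bis(methoxymethoxy)-2-methyl-5-[(2-methylbut-3-en-2-yl)oxy]benzene | Cc1c(OCOC)cc(OC(C)(C)C=C)cc1OCOC | intermediate
9 | 3,5-bis(methoxymethoxy)-4-methyl-6-(3-methylbut-2-en-1-yl)cyclohexa-2,4-dien-1-one (racemic) | O=C1C=C(OCOC)C(C)=C(OCOC)C1CC=C(C)C | intermediate (not isolated)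
10 | 3,5-bis(methoxymethoxy)-4-methyl-2-(3-methylbut-2-en-1-yl)phenol | Cc1c(OCOC)cc(O)c(CC=C(C)C)c1OCOC | intermediate
11 | 2-(hydroxymethyl)-3,5-bis(methoxymethoxy)-4-methyl-6-(3-methylbut-2-en-1-yl)phenol | Cc1c(OCOC)c(CO)c(O)c(CC=C(C)C)c1OCOC | intermediate (not isolated)
12 | 2-hydroxy-4,6-bis(methoxymethoxy)-5-methyl-3-(3-methylbut-2-en-1-yl)benzaldehyde | Cc1c(OCOC)c(C=O)c(O)c(CC=C(C)C)c1OCOC | intermediate
13 | 2-formyl-3,5-bis(methoxymethoxy)-4-methyl-6-(3-methylbut-2-en-1-yl)phenyl trifluoromethanesulfonate | Cc1c(OCOC)c(C=O)c(OS(=O)(=O)C(F)(F)F)c(CC=C(C)C)c1OCOC | intermediate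
14 | 4-methoxyacetophenone | COc1ccc(C(C)=O)cc1 | starting material
15 | lithium 1-(4-methoxyphenyl)ethenolate | [Li]OC(=C)c1ccc(OC)cc1 | intermediate (not isolated)
16 | rac-2-[1-hydroxy-3-(4-methoxyphenyl)-3-oxopropyl]-3,5-bis(methoxymethoxy)-4-methyl-6-(3-methylbut-2-en-1-yl)phenyl trifluoromethanesulfonate | COc1ccc(C(=O)CC(O)c2c(OCOC)c(C)c(OCOC)c(CC=C(C)C)c2OS(=O)(=O)C(F)(F)F)cc1 | intermediate
17 | rac-2-[1-(tert-butyldimethylsilyloxy)-3-(4-methoxyphenyl)-3-oxopropyl]-3,5-bis(methoxymethoxy)-4-methyl-6-(3-methylbut-2-en-1-yl)phenyl trifluoromethanesulfonate | COc1ccc(C(=O)CC(O[Si](C)(C)C(C)(C)C)c2c(OCOC)c(C)c(OCOC)c(CC=C(C)C)c2OS(=O)(=O)C(F)(F)F)cc1 | intermediate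
18 | 2-[(3S)-1-(tert-butyldimethylsilyloxy)-3-hydroxy-3-(4-methoxyphenyl)propyl]-3,5-bis(methoxymethoxy)-4-methyl-6-(3-methylbut-2-en-1-yl)phenyl trifluoromethanesulfonate, both C1 epimers | COc1ccc([C@@H](O)CC(O[Si](C)(C)C(C)(C)C)c2c(OCOC)c(C)c(OCOC)c(CC=C(C)C)c2OS(=O)(=O)C(F)(F)F)cc1 | intermediate
19 | (2S)-4-(tert-butyldimethylsilyloxy)-5,7-bis(methoxymethoxy)-2-(4-methoxyphenyl)-6-methyl-8-(3-methylbut-2-en-1-yl)chromane, both C4 epimers | COc1ccc([C@@H]2CC(O[Si](C)(C)C(C)(C)C)c3c(OCOC)c(C)c(OCOC)c(CC=C(C)C)c3O2)cc1 | intermediate
20 | (2S)-5,7-bis(methoxymethoxy)-2-(4-methoxyphenyl)-6-methyl-8-(3-methylbut-2-en-1-yl)chroman-4-ol, both C4 epimers | COc1ccc([C@@H]2CC(O)c3c(OCOC)c(C)c(OCOC)c(CC=C(C)C)c3O2)cc1 | intermediate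
21 | (2S)-5,7-bis(methoxymethoxy)-2-(4-methoxyphenyl)-6-methyl-8-(3-methylbut-2-en-1-yl)chroman-4-one | COc1ccc([C@@H]2CC(=O)c3c(OCOC)c(C)c(OCOC)c(CC=C(C)C)c3O2)cc1 | intermediate
22 | (2S)-5,7-dihydroxy-2-(4-methoxyphenyl)-6-methyl-8-(3-methylbut-2-en-1-yl)chroman-4-one | COc1ccc([C@@H]2CC(=O)c3c(O)c(C)c(O)c(CC=C(C)C)c3O2)cc1 | target

**Step count**
Total steps: 14. Longest linear sequence: 14 steps (1 to 22); 2-methylbut-3-yn-2-ol and 4-methoxyacetophenone enter directly.

**Steps most likely to fail**

Step 11. Oxidative addition at the triflate carbon, which carries two ortho substituents, may be slow. β-Hydride elimination of the palladium alkoxide, S–O cleavage of the sulfonate or silyl migration from the C4 oxygen to the C2 oxygen may then outrun C–O reductive elimination. The fallback closes ring C at the other bond of O1, by a Mitsunobu etherification that inverts C2. It sets out from ketone 17, which is reduced with the enantiomeric (S)-2-methyl-CBS-oxazaborolidine and catecholborane to the (3R)-carbinol triflate F1. The aryl triflate is then cleaved with aqueous Et4NOH in dioxane to the (3R)-carbinol phenol F2. Treatment with PPh3 and diisopropyl azodicarboxylate in THF at 0 °C should join the phenol oxygen to C2 with inversion and return to the route at 19. Partial ionisation at the 4-methoxybenzylic carbon is the known weakness of this closure, which is why it is held in reserve.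

Step 10. Facial discrimination may be poor, because the bulky β-silyloxy side chain narrows the size difference between the two ketone substituents that the oxazaborolidine reads, and one C4 epimer may be mismatched. The fallback changes the recognition principle to Noyori–Ikariya asymmetric transfer hydrogenation, in which the ruthenium hydride recognises the aryl ring through a CH–π contact and is largely indifferent to the aliphatic side. It sets out from 17, uses RuCl[(S,S)-TsDPEN](p-cymene) in HCO2H/Et3N at rt to 40 °C, leaves the alkene and the triflate untouched, and should return directly at 18. It makes no new compound (F0).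

Step 8. The lithium aldolate of the hindered aldehyde may revert by retro-aldol cleavage, lose water to the enone, or pick up the triflyl group from the neighbouring aryl triflate before it is quenched. The fallback avoids a free alkoxide by a Lewis acid-mediated Mukaiyama aldol. It sets out from 14, which is converted with TMSOTf and Et3N in CH2Cl2 at 0 °C into the trimethylsilyl enol ether F3. Addition of F3 to aldehyde 13 with BF3·OEt2 in CH2Cl2 at –78 °C, followed by aqueous work-up, should return to the route at 16.

**Further compounds**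
F1 | step 11 | 2-[(3R)-1-(tert-butyldimethylsilyloxy)-3-hydroxy-3-(4-methoxyphenyl)propyl]-3,5-bis(methoxymethoxy)-4-methyl-6-(3-methylbut-2-en-1-yl)phenyl trifluoromethanesulfonate, both C1 epimers | COc1ccc([C@H](O)CC(O[Si](C)(C)C(C)(C)C)c2c(OCOC)c(C)c(OCOC)c(CC=C(C)C)c2OS(=O)(=O)C(F)(F)F)cc1
F2 | step 11 | 2-[(3R)-1-(tert-butyldimethylsilyloxy)-3-hydroxy-3-(4-methoxyphenyl)propyl]-3,5-bis(methoxymethoxy)-4-methyl-6-(3-methylbut-2-en-1-yl)phenol, both C1 epimers | COc1ccc([C@H](O)CC(O[Si](C)(C)C(C)(C)C)c2c(OCOC)c(C)c(OCOC)c(CC=C(C)C)c2O)cc1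
F0 | step 10 | none | none
F3 | step 8 | trimethyl{[1-(4-methoxyphenyl)ethenyl]oxy}silane | COc1ccc(C(=C)O[Si](C)(C)C)cc1
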